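**Plan**

- Retrosynthetic cuts, in order: the O7–CH2 bond of the prenyl ether; C1'–C2' and C5'–C6' of ring B; the C≡C bond of a 2-ethynyl group (traced back through the aldehyde to a 2-methyl group); O1–C2 and C2–C3 of ring C; and C4–C4a.
- Enabling feature: ring B is a 4-hydroxy-3-methoxyphenyl group on C2. C3'(OMe) and C4'(O) map onto C2 and C3 of a 1,2-dimethoxy-3-silyloxybutadiene whose C1 methoxyl is expelled on aromatisation. C2 is the acyl-like carbon of the vinylogous ester O1–C2=C3–C4=O, so an ethynyl group there is a propiolate-like dienophile.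
- Forward order: ring A phenol from 2,4,6-trihydroxybenzaldehyde (steps 1–5); side chain and ring C (steps 6–8); methyl to aldehyde to alkyne (steps 9–10); diene (steps 11–13); ring B (step 14); then debenzylation, 7-O-prenylation and desilylation (steps 15–17).
- Stereochemistry: the target has no stereocentre and no stereogenic double bond. The transient centres in 10, 13, 19 and 22 are racemic and are destroyed. Only the 1Z geometry of the diene matters, and it is set in steps 11–12.

Key step: step 14

Assumption: enone 20 and diene 21 are taken as the Z isomers (terminal methoxyl trans to C3), the geometry an s-cis diene requires; racemic transient centres are written without descriptors.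

**Route**

Step 1
Reactants: 1 2,4,6-trihydroxybenzaldehyde
Product: 2 2,4-bis(benzyloxy)-6-hydroxybenzaldehyde
Conditions: BnBr (2.1 equiv), K2CO3 (2.2 equiv), DMF, 0 °C to rt
Reagents that add atoms: benzyl bromide, BrCc1ccccc1
Why: Williamson etherification should take the 4-OH and one ortho OH, while the remaining ortho OH, hydrogen-bonded to the formyl group, is left free.

Step 2
Reactants: 2 2,4-bis(benzyloxy)-6-hydroxybenzaldehyde
Product: 3 2,4-bis(benzyloxy)-6-(methoxymethoxy)benzaldehyde
Conditions: MOMCl, i-Pr2NEt, CH2Cl2, 0 to 40 °C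
Reagents that add atoms: chloromethyl methyl ether, COCCl
Why: Acetal-type O-alkylation of the chelated phenol gives a MOM ether that is orthogonal to benzyl and stable to the peracid and base of the next two steps.

Step 3
Reactants: 3 2,4-bis(benzyloxy)-6-(methoxymethoxy)benzaldehyde
Product: 5 2,4-bis(benzyloxy)-6-(methoxymethoxy)phenol, via aryl formate 4 (not isolated)
Conditions: mCPBA, CH2Cl2, 0 °C to rt; then K2CO3 (cat.), MeOH, rt
Reagents that add atoms: 3-chloroperoxybenzoic acid, OOC(=O)c1cccc(Cl)c1
Why: Baeyer–Villiger (Dakin-type) oxidation, in which the electron-rich trialkoxyaryl group migrates, gives the formate, which is methanolysed in the same flask.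

Step 4
Reactants: 5 2,4-bis(benzyloxy)-6-(methoxymethoxy)phenol
Product: 6 1,5-bis(benzyloxy)-2-methoxy-3-(methoxymethoxy)benzene
Conditions: MeI, K2CO3, DMF, rt
Reagents that add atoms: iodomethane, CI
Why: Williamson O-methylation of the only free phenol fixes the future 8-methoxyl.

Step 5
Reactants: 6 1,5-bis(benzyloxy)-2-methoxy-3-(methoxymethoxy)benzene
Product: 7 3,5-bis(benzyloxy)-2-methoxyphenol
Conditions: HCl (cat.), MeOH–THF, 50 °C
Reagents that add atoms: none
Why: Acid-catalysed acetal exchange removes only the MOM group, since benzyl and methyl aryl ethers are inert to dilute methanolic HCl.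

Step 6
Reactants: 7 3,5-bis(benzyloxy)-2-methoxyphenol, 8 2-(benzyloxy)acetaldehyde
Product: 10 2-(benzyloxy)-1-[4,6-bis(benzyloxy)-2-hydroxy-3-methoxyphenyl]ethan-1-ol (racemic), via bromomagnesium phenoxide 9 (not isolated)
Conditions: EtMgBr (1.0 equiv), Et2O, 0 °C; then 8, CH2Cl2, 0 °C to rt; aq. NH4Cl
Reagents that add atoms: none
Why: Magnesium-phenoxide-templated ortho-hydroxyalkylation delivers the aldehyde through a six-membered chelate to the only free ortho carbon, so the para carbon between the two benzyloxy groups is not attacked; the carbinol centre forms as a racemate and is removed in step 7.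

Step 7
Reactants: 10 2-(benzyloxy)-1-[4,6-bis(benzyloxy)-2-hydroxy-3-methoxyphenyl]ethan-1-ol
Product: 11 2-(benzyloxy)-1-[4,6-bis(benzyloxy)-2-hydroxy-3-methoxyphenyl]ethan-1-one
Conditions: MnO2, CH2Cl2, rt
Reagents that add atoms: none
Why: MnO2 oxidation of an activated benzylic alcohol under neutral conditions should give the hydrogen-bonded ortho-hydroxyaryl ketone without ionising the carbinol to an ortho-quinone methide.

Step 8
Reactants: 11 2-(benzyloxy)-1-[4,6-bis(benzyloxy)-2-hydroxy-3-methoxyphenyl]ethan-1-one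
Product: 14 3,5,7-tris(benzyloxy)-8-methoxy-2-methyl-4H-chromen-4-one, via aryl acetate 12 (not isolated), via 1,3-diketone 13 (not isolated)
Conditions: Ac2O, NaOAc, 170 °C
Reagents that add atoms: acetic anhydride, CC(=O)OC(C)=O
Why: Kostanecki–Robinson chromone synthesis (O-acetylation, acyl transfer to the α-carbon, cyclodehydration), the standard route from ω-alkoxy-2-hydroxyacetophenones to 3-alkoxy-2-methylchromones; only the oxygen next to the methoxyl is free, so ring C can close only to the 8-methoxy isomer.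

Step 9
Reactants: 14 3,5,7-tris(benzyloxy)-8-methoxy-2-methyl-4H-chromen-4-one
Product: 15 3,5,7-tris(benzyloxy)-8-methoxy-4-oxo-4H-chromene-2-carbaldehyde
Conditions: SeO2, PhBr, 150 °C
Reagents that add atoms: selenium dioxide, O=[Se]=O
Why: Riley oxidation of the vinylogously activated 2-methyl group, as established for 3-benzyloxy-2-methyl-4-pyranones and 2-methylchromones, should stop at the aldehyde and leave the benzyl ethers untouched.

Step 10
Reactants: 15 3,5,7-tris(benzyloxy)-8-methoxy-4-oxo-4H-chromene-2-carbaldehyde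
Product: 16 3,5,7-tris(benzyloxy)-2-ethynyl-8-methoxy-4H-chromen-4-one
Conditions: MeC(O)C(N2)P(O)(OMe)2, K2CO3, MeOH–THF, 0 °C to rt
Reagents that add atoms: dimethyl (1-diazo-2-oxopropyl)phosphonate, COP(=O)(OC)C(=[N+]=[N-])C(C)=O
Why: Seyferth–Gilbert homologation with the Ohira–Bestmann reagent (olefination, loss of N2, 1,2-hydrogen shift of the alkylidene carbene) gives the terminal alkyne under mild carbonate conditions, kept cold and short to limit methoxide addition to the product.

Step 11
Reactants: 17 methoxyacetone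
Product: 18 (Z)-4-(dimethylamino)-3-methoxybut-3-en-2-one
Conditions: Me2NCH(OMe)2 (neat), 100 °C
Reagents that add atoms: N,N-dimethylformamide dimethyl acetal, COC(OC)N(C)C
Why: Enaminone formation with the amide acetal should occur at the more readily enolised methoxy-bearing methylene, placing the amino group trans to the acetyl group.

Step 12
Reactants: 18 (Z)-4-(dimethylamino)-3-methoxybut-3-en-2-one
Product: 20 (Z)-3,4-dimethoxybut-3-en-2-one, via keto acetal 19 (not isolated)
Conditions: HCl in dry MeOH (1.2 equiv), rt to 50 °C; then NaOAc, 150 °C, distil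
Reagents that add atoms: methanol, CO
Why: Acid-catalysed alcoholysis of the vinylogous amide gives the β-keto acetal (the amine is trapped as its hydrochloride), and thermal loss of methanol then gives the β-methoxy enone, the way 4-methoxybut-3-en-2-one is made from its acetal; the racemic centre of 19 disappears and the less hindered Z isomer is expected.

Step 13
Reactants: 20 (Z)-3,4-dimethoxybut-3-en-2-one
Product: 21 (1Z)-1,2-dimethoxy-3-(triisopropylsilyloxy)buta-1,3-diene
Conditions: i-Pr3SiOTf, Et3N, Et2O, 0 °C to rt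
Reagents that add atoms: triisopropylsilyl trifluoromethanesulfonate, CC(C)[Si](OS(=O)(=O)C(F)(F)F)(C(C)C)C(C)C
Why: Soft enolisation and O-silylation of the methyl ketone, the standard preparation of 1-alkoxy-3-silyloxybutadienes, leaves the C1=C2 geometry untouched and installs a silyl group robust enough to serve later as the 4'-O protecting group.

Step 14
Reactants: 16 3,5,7-tris(benzyloxy)-2-ethynyl-8-methoxy-4H-chromen-4-one, 21 (1Z)-1,2-dimethoxy-3-(triisopropylsilyloxy)buta-1,3-diene
Product: 23 3,5,7-tris(benzyloxy)-8-methoxy-2-[3-methoxy-4-(triisopropylsilyloxy)phenyl]-4H-chromen-4-one, via cyclohexadiene cycloadduct 22 (not isolated)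
Conditions: 21 (3 equiv), toluene, 110 °C, sealed tube; then PPTS (cat.), CH2Cl2, rt
Reagents that add atoms: none
Why: Proposed new method: the closest known reaction type is the Diels–Alder/aromatisation of 1-alkoxy-3-silyloxybutadienes with propiolates, ynones and electron-poor arylacetylenes, which gives para-oxygenated arenes by loss of the alcohol; here C2 of the chromone is the acyl-like carbon of a vinylogous ester, so the ethynyl group on it should behave as a vinylogous propiolate. The diene terminus C4, made nucleophilic by the 3-silyloxy group and through conjugation by the 1-methoxyl, bonds to the terminal alkyne carbon and diene C1 to the internal one, either in a concerted asynchronous (4+2) cycloaddition or, in the limit, by conjugate addition followed by ring closure, both leading to adduct 22. Ring B is closed as a six-membered carbocycle by intermolecular (4+2) annulation, with C1'–C2' and C5'–C6' both formed in this step. PPTS then ionises the doubly allylic methoxyl of 22 and loss of a proton from the ring CH2 gives the arene with the aryl silyl ether intact; the single stereocentre of 22 is racemic and is erased, so no stereocontrol is needed. The step needs regioselectivity (methoxyl at C3', silyloxy at C4') and chemoselectivity for the alkyne over C2=C3: the first follows from the matched polarity just described, the second from C2=C3 being tetrasubstituted and donor-substituted.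

Step 15
Reactants: 23 3,5,7-tris(benzyloxy)-8-methoxy-2-[3-methoxy-4-(triisopropylsilyloxy)phenyl]-4H-chromen-4-one
Product: 24 3,5,7-trihydroxy-8-methoxy-2-[3-methoxy-4-(triisopropylsilyloxy)phenyl]-4H-chromen-4-one
Conditions: H2 (1 atm), Pd/C, EtOAc–THF, rt
Reagents that add atoms: none
Why: Hydrogenolysis of the three benzyl ethers over Pd/C should leave the pyranone double bond, the methyl ethers and the aryl silyl ether untouched.

Step 16
Reactants: 24 3,5,7-trihydroxy-8-methoxy-2-[3-methoxy-4-(triisopropylsilyloxy)phenyl]-4H-chromen-4-one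
Product: 25 3,5-dihydroxy-8-methoxy-2-[3-methoxy-4-(triisopropylsilyloxy)phenyl]-7-[(3-methylbut-2-en-1-yl)oxy]-4H-chromen-4-one
Conditions: prenyl bromide (1.05 equiv), K2CO3 (1.1 equiv), DMF, 0 °C to rt
Reagents that add atoms: 1-bromo-3-methylbut-2-ene, CC(C)=CCBr
Why: Williamson etherification with one equivalent of base should select the 7-OH, the most acidic hydroxyl (para to the carbonyl and not chelated), over the 3-OH and 5-OH, which are hydrogen-bonded to C4=O.

Step 17
Reactants: 25 3,5-dihydroxy-8-methoxy-2-[3-methoxy-4-(triisopropylsilyloxy)phenyl]-7-[(3-methylbut-2-en-1-yl)oxy]-4H-chromen-4-one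
Product: 26 3,5-dihydroxy-2-(4-hydroxy-3-methoxyphenyl)-8-methoxy-7-[(3-methylbut-2-en-1-yl)oxy]-4H-chromen-4-one (CNP0210396.0)
Conditions: Bu4NF, AcOH, THF, 0 °C
Reagents that add atoms: none
Why: Fluoride-mediated cleavage of the aryl silyl ether, buffered with acetic acid, frees the 4'-OH without acid or hydrogen, so the prenyl ether survives.

**Compound list**

1 | 2,4,6-trihydroxybenzaldehyde | O=Cc1c(O)cc(O)cc1O | starting material
2 | 2,4-bis(benzyloxy)-6-hydroxybenzaldehyde | O=Cc1c(O)cc(OCc2ccccc2)cc1OCc1ccccc1 | intermediate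
3 | 2,4-bis(benzyloxy)-6-(methoxymethoxy)benzaldehyde | COCOc1cc(OCc2ccccc2)cc(OCc2ccccc2)c1C=O | intermediate
4 | 2,4-bis(benzyloxy)-6-(methoxymethoxy)phenyl formate | COCOc1cc(OCc2ccccc2)cc(OCc2ccccc2)c1OC=O | intermediate (not isolated)
5 | 2,4-bis(benzyloxy)-6-(methoxymethoxy)phenol | COCOc1cc(OCc2ccccc2)cc(OCc2ccccc2)c1O | intermediate
6 | 1,5-bis(benzyloxy)-2-methoxy-3-(methoxymethoxy)benzene | COCOc1cc(OCc2ccccc2)cc(OCc2ccccc2)c1OC | intermediate
7 | 3,5-bis(benzyloxy)-2-methoxyphenol | COc1c(O)cc(OCc2ccccc2)cc1OCc1ccccc1 | intermediate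
8 | 2-(benzyloxy)acetaldehyde | O=CCOCc1ccccc1 | starting material
9 | bromomagnesium 3,5-bis(benzyloxy)-2-methoxyphenoxide | COc1c(O[Mg]Br)cc(OCc2ccccc2)cc1OCc1ccccc1 | intermediate (not isolated)
10 | 2-(benzyloxy)-1-[4,6-bis(benzyloxy)-2-hydroxy-3-methoxyphenyl]ethan-1-ol (racemic) | COc1c(O)c(C(O)COCc2ccccc2)c(OCc2ccccc2)cc1OCc1ccccc1 | intermediate
11 | 2-(benzyloxy)-1-[4,6-bis(benzyloxy)-2-hydroxy-3-methoxyphenyl]ethan-1-one | COc1c(O)c(C(=O)COCc2ccccc2)c(OCc2ccccc2)cc1OCc1ccccc1 | intermediate
12 | 2-[(benzyloxy)acetyl]-3,5-bis(benzyloxy)-6-methoxyphenyl acetate | COc1c(OC(C)=O)c(C(=O)COCc2ccccc2)c(OCc2ccccc2)cc1OCc1ccccc1 | intermediate (not isolated)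
13 | 2-(benzyloxy)-1-[4,6-bis(benzyloxy)-2-hydroxy-3-methoxyphenyl]butane-1,3-dione (racemic, enolisable) | COc1c(O)c(C(=O)C(OCc2ccccc2)C(C)=O)c(OCc2ccccc2)cc1OCc1ccccc1 | intermediate (not isolated)
14 | 3,5,7-tris(benzyloxy)-8-methoxy-2-methyl-4H-chromen-4-one | Cc1oc2c(OC)c(OCc3ccccc3)cc(OCc3ccccc3)c2c(=O)c1OCc1ccccc1 | intermediate
15 | 3,5,7-tris(benzyloxy)-8-methoxy-4-oxo-4H-chromene-2-carbaldehyde | O=Cc1oc2c(OC)c(OCc3ccccc3)cc(OCc3ccccc3)c2c(=O)c1OCc1ccccc1 | intermediate
16 | 3,5,7-tris(benzyloxy)-2-ethynyl-8-methoxy-4H-chromen-4-one | C#Cc1oc2c(OC)c(OCc3ccccc3)cc(OCc3ccccc3)c2c(=O)c1OCc1ccccc1 | intermediate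
17 | methoxyacetone | COCC(C)=O | starting material
18 | (Z)-4-(dimethylamino)-3-methoxybut-3-en-2-one | CN(C)/C=C(\OC)C(C)=O | intermediate
19 | 3,4,4-trimethoxybutan-2-one (racemic) | COC(OC)C(OC)C(C)=O | intermediate (not isolated)
20 | (Z)-3,4-dimethoxybut-3-en-2-one | CO/C=C(\OC)C(C)=O | intermediate
21 | (1Z)-1,2-dimethoxy-3-(triisopropylsilyloxy)buta-1,3-diene | CO/C=C(\OC)C(=C)O[Si](C(C)C)(C(C)C)C(C)C | intermediate
22 | 3,5,7-tris(benzyloxy)-2-[5,6-dimethoxy-4-(triisopropylsilyloxy)cyclohexa-1,4-dien-1-yl]-8-methoxy-4H-chromen-4-one (racemic) | COC1C(OC)=C(O[Si](C(C)C)(C(C)C)C(C)C)CC=C1c2oc3c(OC)c(OCc4ccccc4)cc(OCc4ccccc4)c3c(=O)c2OCc5ccccc5 | intermediate (not isolated)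
23 | 3,5,7-tris(benzyloxy)-8-methoxy-2-[3-methoxy-4-(triisopropylsilyloxy)phenyl]-4H-chromen-4-one | COc1cc(-c2oc3c(OC)c(OCc4ccccc4)cc(OCc4ccccc4)c3c(=O)c2OCc2ccccc2)ccc1O[Si](C(C)C)(C(C)C)C(C)C | intermediate
24 | 3,5,7-trihydroxy-8-methoxy-2-[3-methoxy-4-(triisopropylsilyloxy)phenyl]-4H-chromen-4-one | COc1cc(-c2oc3c(OC)c(O)cc(O)c3c(=O)c2O)ccc1O[Si](C(C)C)(C(C)C)C(C)C | intermediate
25 | 3,5-dihydroxy-8-methoxy-2-[3-methoxy-4-(triisopropylsilyloxy)phenyl]-7-[(3-methylbut-2-en-1-yl)oxy]-4H-chromen-4-one | COc1cc(-c2oc3c(OC)c(OCC=C(C)C)cc(O)c3c(=O)c2O)ccc1O[Si](C(C)C)(C(C)C)C(C)C | intermediate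
26 | 3,5-dihydroxy-2-(4-hydroxy-3-methoxyphenyl)-8-methoxy-7-[(3-methylbut-2-en-1-yl)oxy]-4H-chromen-4-one | COc1cc(-c2oc3c(OC)c(OCC=C(C)C)cc(O)c3c(=O)c2O)ccc1O | target

**Step count**

Total: 17 steps. Longest linear sequence: 14 steps (steps 1–10 and 14–17); steps 11–13 prepare the diene separately.

**Steps most likely to fail**

Step 14 (proposed new method). The diene may hydrolyse or oligomerise faster than it adds to the moderately activated alkyne, or conjugate addition may stop at an open-chain adduct that does not close. The fallback brings ring B in ready-made by known Baker–Venkataraman-type chemistry; it sets out from ketone 11 and returns at 23. Vanillic acid is bis-silylated (i-Pr3SiCl, imidazole, DMF) to triisopropylsilyl 3-methoxy-4-(triisopropylsilyloxy)benzoate F1. Oxalyl chloride with catalytic DMF converts the silyl ester into 3-methoxy-4-(triisopropylsilyloxy)benzoyl chloride F2. Ketone 11 is deprotonated with LiN(SiMe3)2 (3 equiv, THF, −78 °C) and C-acylated by F2 to give 2-(benzyloxy)-1-[4,6-bis(benzyloxy)-2-hydroxy-3-methoxyphenyl]-3-[3-methoxy-4-(triisopropylsilyloxy)phenyl]propane-1,3-dione F3. Cyclodehydration (p-TsOH cat., toluene, 80 °C) then closes ring C to 23.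

Step 6. The electron-rich benzylic alkoxide may ionise to an ortho-quinone methide that is captured by a second phenoxide (diarylmethane formation), or the enolisable aldehyde may self-condense before it is delivered to the ring. The fallback switches to electrophilic acylation; it sets out from phenol 7 and returns at ketone 11, replacing steps 6 and 7. O-Acylation with benzyloxyacetyl chloride (Et3N, CH2Cl2, 0 °C) gives 3,5-bis(benzyloxy)-2-methoxyphenyl (benzyloxy)acetate F4. Fries rearrangement (BF3·OEt2, CH2Cl2, rt to 40 °C), in which the boron-chelated ortho-hydroxy ketone is the thermodynamic product, then gives 11.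

Step 16. Alkylation may continue at O3 or occur at C6, eroding the site selectivity for O7. The fallback leaves only the 7-OH free before the prenyl group is introduced; it sets out from triol 24 and returns at 25. Peracetylation (Ac2O, pyridine) gives 8-methoxy-2-[3-methoxy-4-(triisopropylsilyloxy)phenyl]-4-oxo-4H-chromene-3,5,7-triyl triacetate F5. Selective thiolysis of the most activated aryl ester (PhSH, imidazole, N-methylpyrrolidone, 0 °C to rt) gives 7-hydroxy-8-methoxy-2-[3-methoxy-4-(triisopropylsilyloxy)phenyl]-4-oxo-4H-chromene-3,5-diyl diacetate F6. Mitsunobu etherification with 3-methylbut-2-en-1-ol (PPh3, diisopropyl azodicarboxylate, THF) gives 8-methoxy-2-[3-methoxy-4-(triisopropylsilyloxy)phenyl]-7-[(3-methylbut-2-en-1-yl)oxy]-4-oxo-4H-chromene-3,5-diyl diacetate F7. Ammonolysis of the two acetates (NH3, MeOH, 0 °C) then gives 25.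

**Further compounds**

F1 | step 14 | triisopropylsilyl 3-methoxy-4-(triisopropylsilyloxy)benzoate | COc1cc(C(=O)O[Si](C(C)C)(C(C)C)C(C)C)ccc1O[Si](C(C)C)(C(C)C)C(C)C
F2 | step 14 | 3-methoxy-4-(triisopropylsilyloxy)benzoyl chloride | COc1cc(C(Cl)=O)ccc1O[Si](C(C)C)(C(C)C)C(C)C
F3 | step 14 | 2-(benzyloxy)-1-[4,6-bis(benzyloxy)-2-hydroxy-3-methoxyphenyl]-3-[3-methoxy-4-(triisopropylsilyloxy)phenyl]propane-1,3-dione | COc1cc(C(=O)C(OCc2ccccc2)C(=O)c2c(O)c(OC)c(OCc3ccccc3)cc2OCc2ccccc2)ccc1O[Si](C(C)C)(C(C)C)C(C)C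
F4 | step 6 | 3,5-bis(benzyloxy)-2-methoxyphenyl (benzyloxy)acetate | COc1c(OC(=O)COCc2ccccc2)cc(OCc2ccccc2)cc1OCc1ccccc1
F5 | step 16 | 8-methoxy-2-[3-methoxy-4-(triisopropylsilyloxy)phenyl]-4-oxo-4H-chromene-3,5,7-triyl triacetate | COc1cc(-c2oc3c(OC)c(OC(C)=O)cc(OC(C)=O)c3c(=O)c2OC(C)=O)ccc1O[Si](C(C)C)(C(C)C)C(C)C
F6 | step 16 | 7-hydroxy-8-methoxy-2-[3-methoxy-4-(triisopropylsilyloxy)phenyl]-4-oxo-4H-chromene-3,5-diyl diacetate | COc1cc(-c2oc3c(OC)c(O)cc(OC(C)=O)c3c(=O)c2OC(C)=O)ccc1O[Si](C(C)C)(C(C)C)C(C)C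
F7 | step 16 | 8-methoxy-2-[3-methoxy-4-(triisopropylsilyloxy)phenyl]-7-[(3-methylbut-2-en-1-yl)oxy]-4-oxo-4H-chromene-3,5-diyl diacetate | COc1cc(-c2oc3c(OC)c(OCC=C(C)C)cc(OC(C)=O)c3c(=O)c2OC(C)=O)ccc1O[Si](C(C)C)(C(C)C)C(C)C
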